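Our closed, stirred vessel holds a racemate, 10 mM of each hand, with 30.0 mM of coupling partner and a single-handed free catalyst, while a racemization catalyst can turn one hand into the other.

in all of them: left-handed substrate 10 mM; right-handed substrate 10 mM; free catalyst 0.11 mM

| run | coupling partner | racemization catalyst | remark | time |
|---|---|---|---|---|
| beta | 30 mM | 6.7 µM | run made earlier |  |
| zeta | 30 mM | 15 µM | run made earlier |  |
| flask | 30.0 mM | 10 µM |  | 25 min |

- beta (time / min: left-handed substrate / %, right-handed substrate / %): 2.50: 5.4, 12.2; 8.00: 1.2, 3.8; 15.0: 0.2, 2.1; 20.0: 0.6, 1.3; 30.0: 0, 0.1
- zeta (time / min: left-handed substrate / %, right-handed substrate / %): 2.50: 6.2, 12.8; 8.00: 1.5, 4.4; 15.0: 1.0, 1.6; 20.0: 0, 1.2; 30.0: 0.7, 0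

(each reading ± 0.5 percentage points)

- part of the left-handed substrate and right-handed substrate charged together that has reacted at 25 min
- excess of left-handed product over right-handed product in the product at 25 min
- excess of right-handed substrate over left-handed substrate among what is left of the two at 25 min

- free catalyst is single-handed; left-handed substrate and right-handed substrate are mirror images of each other, charged as a racemate, each of them at the stated concentration
- the analysis behind the earlier runs scatters by 0.5 percentage points, standard deviation
- an excess is below zero if the other one leads

How selective is the free catalyst? We count half-lives: n is the number of halvings a substrate has undergone from its own charge. At 2.50 min, averaging beta and zeta, the left-handed substrate keeps 11.6% of its charge, so n_L = 3.11. The right-handed substrate keeps 25.0%, so n_R = 2.00. The selectivity factor s, the ratio n_L/n_R of half-lives lived by the two hands, reads 1.55.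

How far does the pair go? Averaged over beta and zeta, it falls from 5.45% at 8.00 min to 1.55% at 20.0 min, which reads as a tail half-life of 6.62 min. If the tail keeps that half-life, we reckon 0.918% left at 25 min, so c is near 99.1%.

What will the excess do? With s acting unopposed, the right-handed substrate has lived n_L/s half-lives. At 15.0 min, that means 5.81% of its charge and an excess of 65.7%. The pooled beta and zeta readings at that time give 51.0%, lower than that figure, though this is a reading that carries their scatter, and we commit to about that value for eS.

The forecast gives c = 99.2%, eP = 2.5% and eS = 55%, holding of the ratio of right-handed to left-handed substrate that “slow racemization (roughly 0.02 per minute) holds it near 3.5”.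

The flask gives c = 98.8%, eP = 4.60% and eS = 37.5%, lower in eS than the forecast's figure and ours.

    coupling partner + free catalyst + left-handed substrate → free catalyst + left-handed product (k = 13000 L² mol⁻² s⁻¹)
    coupling partner + free catalyst + right-handed substrate → free catalyst + right-handed product (k = 7700 L² mol⁻² s⁻¹)
    left-handed substrate + racemization catalyst ⇌ right-handed substrate + racemization catalyst, rate k3*[racemization catalyst]*[left-handed substrate] forward; the back reaction follows from the equilibrium constant (k = 260 L mol⁻¹ s⁻¹)
    2 coupling partner → homo dimer (k = 0.160 L mol⁻¹ s⁻¹)
    coupling partner ⇌ dormant form (K = 0.170, k = 0.00410 s⁻¹)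
    2 racemization catalyst ⇌ resting dimer, settled at all times (K = 1.00 × 10⁶ L mol⁻¹)

Up to 25.0 min in the flask, a net 2.04% of the pair, counted on both substrates charged together, passed from right-handed to left-handed substrate. There the left-handed substrate keeps 0.77% of its charge; s unopposed pairs that with 4.37% of the right-handed substrate's charge, and the right-handed substrate keeps 1.7%. In the neighbour flask with 0.044 mM of free catalyst, the left-handed substrate keeps 12%; s unopposed pairs that with 25.5%, and the right-handed substrate keeps 17%, with an excess of 16.2%.

All runs were computed with constants of no real substance, and the scatter is random.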